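**Retrosynthetic overview**
- Target ⇒ its free secondary alcohol (acetate C–O), acetylated in the flask in which the alcohol is formed.
- Hydroxy coumarin ⇒ acyclic 3-[(R)-6,7-epoxygeranyloxy]phenyl propiolate. Two C–C bonds are disconnected together: the CMe2–CH bond of the cyclohexane (epoxy-ene closure) and C4–C4a of the coumarin (alkyne hydroarylation).
- Ring order: the benzene ring is bought; one gold catalyst closes the cyclohexane first (−40 °C) and the pyranone second (on warming), in one flask.
- Aryl propiolate ⇒ propiolic acid + 3-[(R)-6,7-epoxygeranyloxy]phenol (ester C–O); the epoxide comes from asymmetric epoxidation of the terminal olefin and later controls the second stereocentre.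
- 3-(Geranyloxy)phenol ⇒ resorcinol + geranyl bromide (ether C–O).

Assumption: the roughly 90–95% ee expected from the catalytic asymmetric epoxidation is raised to single-enantiomer quality by one recrystallisation (or a chiral HPLC pass) of the target.

**Route**

Step 1
Reactants: 1 resorcinol (benzene-1,3-diol, 3 equiv); 2 geranyl bromide ((2E)-1-bromo-3,7-dimethylocta-2,6-diene)
Product: 3 3-{[(2E)-3,7-dimethylocta-2,6-dien-1-yl]oxy}phenol
Conditions: K2CO3 (1.2 equiv), DMF, 23 °C
Reagents that add atoms: none
Why: Williamson ether synthesis (SN2 of the monophenoxide on the primary allylic bromide); excess water-soluble resorcinol suppresses the bis-ether, the polar aprotic solvent favours O- over C-alkylation, the E olefin is untouched and no stereocentre is formed.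

Step 2
Reactants: 3 3-{[(2E)-3,7-dimethylocta-2,6-dien-1-yl]oxy}phenol
Product: 4 3-{[(2E)-5-[(2R)-3,3-dimethyloxiran-2-yl]-3-methylpent-2-en-1-yl]oxy}phenol
Conditions: 1,2:4,5-di-O-isopropylidene-β-D-erythro-2,3-hexodiulo-2,6-pyranose (D-fructose-derived Shi ketone, 2 equiv), Oxone (2KHSO5·KHSO4·K2SO4), NaHCO3, MeCN–aq. disodium ethylenediaminetetraacetate, pH 7.5–8, 0 °C
Reagents that add atoms: Oxone (potassium peroxymonosulfate, KHSO5), [K+].[O-]S(=O)(=O)OO
Why: Shi asymmetric epoxidation: the chiral dioxirane transfers oxygen through a spiro transition state to the electron-rich terminal olefin (the 2,3-olefin is deactivated by the allylic aryloxy group), the D-fructose-derived ketone gives the (R)-epoxide, and at pH 7.5–8 the phenol (pKa about 9.6) stays protonated and is not oxidised.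

Step 3
Reactants: 4 3-{[(2E)-5-[(2R)-3,3-dimethyloxiran-2-yl]-3-methylpent-2-en-1-yl]oxy}phenol; 5 propiolic acid (prop-2-ynoic acid)
Product: 7 3-{[(2E)-5-[(2R)-3,3-dimethyloxiran-2-yl]-3-methylpent-2-en-1-yl]oxy}phenyl prop-2-ynoate, via O-propioloyl isourea 6 (not isolated)
Conditions: DCC, 4-(dimethylamino)pyridine (5 mol %), CH2Cl2, −20 → 0 °C, 5 added last, dropwise
Reagents that add atoms: none
Why: Steglich-type carbodiimide esterification through the O-acylisourea; adding the acid slowly to the cold phenol/DCC mixture keeps free propiolic acid (pKa about 1.9) away from the acid-labile epoxide, and the stereocentre is not involved.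

Step 4
Reactants: 7 3-{[(2E)-5-[(2R)-3,3-dimethyloxiran-2-yl]-3-methylpent-2-en-1-yl]oxy}phenyl prop-2-ynoate
Product: 10 7-{[(1S,3R)-3-acetoxy-2,2-dimethyl-6-methylidenecyclohexyl]methoxy}-2H-chromen-2-one (CNP0300702.1), via cyclohexanol aryl propiolate 8 (not isolated), via hydroxy coumarin 9 (not isolated)
Conditions: AuCl3 (5 mol %), AgOTf (15 mol %), 2,6-di-tert-butylpyridine (10 mol %), CH2Cl2, −40 → 23 °C; then pyridine, Ac2O, 4-(dimethylamino)pyridine (10 mol %), 23 °C, same flask
Reagents that add atoms: acetic anhydride, CC(=O)OC(C)=O
Why: Proposed new method: Au(OTf)3 formed in situ (trivalent gold) is both oxophilic and carbophilic, and the two reacting sites are insulated from each other. At −40 °C it opens the epoxide at its tertiary carbon and the 2,3-olefin closes the six-membered carbocycle through a chair transition state with the C–O bond and the aryloxymethyl arm both equatorial; the epoxide carbon keeps its R configuration and fixes the new centre as S (1,3-cis), and the tertiary cation loses a methyl proton to the hindered base to give the exocyclic methylene (8). On warming, the same catalyst π-activates the propiolate for 6-endo attack by the arene carbon para to the ether oxygen (less hindered than the position between the two oxygens), and protodeauration closes the pyranone (9). Pyridine then stops the catalyst and the alcohol is acetylated in the same flask. The closest known reactions are the Lewis acid epoxy-ene cyclization of 6,7-epoxygeranyl esters and of epoxy terpenyl coumarin ethers, the gold-catalysed intramolecular hydroarylation of aryl alkynoates to coumarins, and the AuCl3/AgOTf-catalysed Friedel–Crafts ring closure of epoxides.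

**Compound list**

1 | resorcinol (benzene-1,3-diol) | Oc1cccc(O)c1 | starting material
2 | geranyl bromide, (2E)-1-bromo-3,7-dimethylocta-2,6-diene | CC(C)=CCC/C(C)=C/CBr | starting material
3 | 3-{[(2E)-3,7-dimethylocta-2,6-dien-1-yl]oxy}phenol | CC(C)=CCC/C(C)=C/COc1cccc(O)c1 | intermediate
4 | 3-{[(2E)-5-[(2R)-3,3-dimethyloxiran-2-yl]-3-methylpent-2-en-1-yl]oxy}phenol | CC1(C)O[C@@H]1CC/C(C)=C/COc1cccc(O)c1 | intermediate
5 | propiolic acid (prop-2-ynoic acid) | C#CC(=O)O | starting material
6 | N,N'-dicyclohexyl-O-propioloylisourea (formed in the flask, not isolated) | C#CC(=O)OC(=NC1CCCCC1)NC1CCCCC1 | intermediate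
7 | 3-{[(2E)-5-[(2R)-3,3-dimethyloxiran-2-yl]-3-methylpent-2-en-1-yl]oxy}phenyl prop-2-ynoate | CC1(C)O[C@@H]1CC/C(C)=C/COc1cccc(OC(=O)C#C)c1 | intermediate
8 | 3-{[(1S,3R)-3-hydroxy-2,2-dimethyl-6-methylidenecyclohexyl]methoxy}phenyl prop-2-ynoate (formed in the flask, not isolated) | C=C1CC[C@@H](O)C(C)(C)[C@H]1COc1cccc(OC(=O)C#C)c1 | intermediate
9 | 7-{[(1S,3R)-3-hydroxy-2,2-dimethyl-6-methylidenecyclohexyl]methoxy}-2H-chromen-2-one (formed in the flask, not isolated) | C=C1CC[C@@H](O)C(C)(C)[C@H]1COc1ccc2ccc(=O)oc2c1 | intermediate
10 | 7-{[(1S,3R)-3-acetoxy-2,2-dimethyl-6-methylidenecyclohexyl]methoxy}-2H-chromen-2-one, i.e. (1R,3S)-2,2-dimethyl-4-methylidene-3-{[(2-oxo-2H-chromen-7-yl)oxy]methyl}cyclohexyl acetate | C=C1CC[C@@H](OC(C)=O)C(C)(C)[C@H]1COc1ccc2ccc(=O)oc2c1 | target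

**Summary and risks**

Total step count: 4. Longest linear sequence: 4 steps (1 → 3 → 4 → 7 → 10).

The three steps most likely to fail, in order of risk:

Step 4 (gold-mediated double cyclization and acetylation). The likely failures are loss of the ring proton instead of the methyl proton (endocyclic olefin isomers), rearrangement of the epoxide to a ketone, ionisation of the allylic aryl ether before the carbocycle closes, and some ring closure between the two oxygens (5-alkoxy coumarin). The fallback sets out from 7 and separates the two ring closures under catalysts that each do one job. Ph3PAuNTf2 (monovalent gold, 2 mol %, CH2Cl2, 23 °C) is too weakly oxophilic to open the epoxide and gives only the hydroarylation product 7-{[(2E)-5-[(2R)-3,3-dimethyloxiran-2-yl]-3-methylpent-2-en-1-yl]oxy}-2H-chromen-2-one F1. Cp2TiCl (trivalent titanium, from Cp2TiCl2 and Mn dust, THF, 23 °C) then opens the epoxide of F1 homolytically; the tertiary radical closes 6-endo through the same chair, is captured by a second Cp2TiCl and loses a β-hydrogen from the methyl group, which gives the exocyclic methylene selectively. This comes back to the route at 9, which is acetylated (Ac2O, pyridine, 4-(dimethylamino)pyridine) to 10.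

Step 2 (asymmetric epoxidation beside a free, electron-rich phenol). The likely failures are oxidation of the arene by the peroxide system and some epoxidation of the 2,3-olefin. The fallback sets out from 3 and masks the phenol: triisopropylsilyl chloride and imidazole in DMF give {3-{[(2E)-3,7-dimethylocta-2,6-dien-1-yl]oxy}phenoxy}tri(propan-2-yl)silane F2. The same ketone then epoxidises F2 under the catalytic K2CO3-buffered protocol (pH 10.5, 0 °C) to {3-{[(2E)-5-[(2R)-3,3-dimethyloxiran-2-yl]-3-methylpent-2-en-1-yl]oxy}phenoxy}tri(propan-2-yl)silane F3. Bu4NF in THF at 0 °C removes the silyl group and comes back to the route at 4.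

Step 3 (esterification with a strong acid beside the epoxide). The likely failure is acid opening of the epoxide, with loss of the sensitive aryl propiolate on purification as a second concern. The fallback sets out from 3 and reverses the order of events: 3 and 5 are coupled first (DCC, CH2Cl2, 0 °C; no epoxide is present) to give 3-{[(2E)-3,7-dimethylocta-2,6-dien-1-yl]oxy}phenyl prop-2-ynoate F4. F4 is then epoxidised by the same ketone under the NaHCO3-buffered protocol of step 2 (pH 7.5–8, 0 °C, short reaction time to spare the aryl ester), which comes back to the route at 7.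

Further compounds
F1 | step 4 | 7-{[(2E)-5-[(2R)-3,3-dimethyloxiran-2-yl]-3-methylpent-2-en-1-yl]oxy}-2H-chromen-2-one | CC1(C)O[C@@H]1CC/C(C)=C/COc1ccc2ccc(=O)oc2c1
F2 | step 2 | {3-{[(2E)-3,7-dimethylocta-2,6-dien-1-yl]oxy}phenoxy}tri(propan-2-yl)silane | CC(C)=CCC/C(C)=C/COc1cccc(O[Si](C(C)C)(C(C)C)C(C)C)c1
F3 | step 2 | {3-{[(2E)-5-[(2R)-3,3-dimethyloxiran-2-yl]-3-methylpent-2-en-1-yl]oxy}phenoxy}tri(propan-2-yl)silane | CC1(C)O[C@@H]1CC/C(C)=C/COc1cccc(O[Si](C(C)C)(C(C)C)C(C)C)c1
F4 | step 3 | 3-{[(2E)-3,7-dimethylocta-2,6-dien-1-yl]oxy}phenyl prop-2-ynoate | CC(C)=CCC/C(C)=C/COc1cccc(OC(=O)C#C)c1
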